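All constants were chosen freely.

A small charge of racemate goes into the flasks larch, cedar and ash, where reagent and a single-handed catalyst turn it into product, and what counts is how much of it ends as left-handed product.

| flask | left-handed substrate | reagent | catalyst | right-handed substrate | time | remark | temperature |
|---|---|---|---|---|---|---|---|
| larch | 0.020 M | 0.0800 M | 20 µM | 0.020 M | 8.0 s | at 35 °C until 4.0 s, from then on at 50 °C |  |
| cedar | 0.020 M | 0.0800 M | 20 µM | 0.020 M | 8.0 s |  | 50 °C |
| ash | 0.020 M | 0.0800 M | 20 µM | 0.020 M | 8.0 s |  | 35 °C |

    reagent + catalyst + left-handed substrate → catalyst + left-handed product (k1 = 35000 /M²/s, Ea1 = 10.0 kJ/mol)
    reagent + catalyst + right-handed substrate → catalyst + right-handed product (k2 = 14000 /M²/s, Ea2 = 20.0 kJ/mol)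
    left-handed substrate ⇌ right-handed substrate (k3 = 1.1 /s, Ea3 = 86.0 kJ/mol)
    left-handed product ⇌ right-handed product (k4 = 0.066 /s, Ea4 = 77.0 kJ/mol)
    (constants at 50 °C)

- catalyst is single-handed; left-handed substrate and right-handed substrate are mirror images of each other, charged as a racemate, each of them at the stated concentration
- constants are those at 50 °C; use the activation energies for any other temperature

- the flask that comes out highest in amount of left-handed product, in percent of the left-handed substrate and right-handed substrate together charged, or "all alike" when all lie within 1.5 percentage points (larch / cedar / ash / all alike)
- left-handed product at the end, in percent of the left-handed substrate and right-handed substrate together charged, larch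
- left-handed product at the end, in percent of the left-handed substrate and right-handed substrate together charged, cedar
- left-handed product at the end, in percent of the left-handed substrate and right-handed substrate together charged, ash

Minutes of the meeting. I proposed that we follow the fraction of substrate left and not the product made, and that we carry one number, the spending constant, which is the mean of the two catalysed constants times c(reagent) and c(catalyst), a pseudo-first-order constant for the pooled substrate, 0.0312 /s in ash. I argued that the pool may be treated as racemic because in ash the substrates relax with a half-life of 1.50 s, far shorter than the 22.2 s of spending. Taking c(reagent) at its charge, I reckoned the fraction left at 8.0 s as 77.9% in ash and, with 0.0392 /s, as 73.1% in cedar.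

A colleague objected that cedar spends more substrate than ash but that spent substrate goes to both products, and that the relaxation of the products speeds up by 4.0 from ash to cedar, against 1.2 for the catalysed turning of left-handed substrate. I accepted this and took the excess at birth, 0.500 in ash and 0.429 in cedar, damped by that relaxation over a mean product age of 4.00 s. This gave me left-handed product of 15.9% in ash and 16.9% in cedar, which lie 1 percentage point apart, inside the margin of 1.5 points. Asked about larch, I answered that it runs on the constants of ash until 4.0 s and on those of cedar afterwards, so I placed it between them, and I committed to no flask standing out.

The forecast also said all alike, with 15% for larch, and with 15.8% for cedar and 14.7% for ash, these last two below my figures for those flasks, and with product racemisation “largely offsetting the faster conversion”.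

The simulation gives all alike, with 15.0% in larch, 15.8% in cedar and 14.8% in ash.

In ash the two substrates keep 77% and 82% of their charges, a mean of 79.5% against my 77.9%. The neighbouring flask is ash with 0.020 M of reagent, 1.00 equiv to left-handed substrate, and the spending constant scales with c(reagent) to 0.007789 /s. That gives a fraction left of 94.0% and left-handed product of 4.34% by the same reckoning. In that flask 94% of left-handed substrate and 95% of right-handed substrate remain, and left-handed product stands at 4.07%.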